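## Structural features

The target is a flavonolignan in which a tricin unit (chromen-4-one rings A and C with the 5- and 7-hydroxyls, ring B a 3,5-dimethoxyphenyl at C2) is joined through its 4'-oxygen to Cβ of a three-carbon chain. Cα of the chain bears ring G (4-hydroxy-3-methoxyphenyl) and a free secondary hydroxyl, and the Cγ oxygen is esterified with (E)-p-coumaric acid. The only stereocentres are the neighbouring Cα (R) and Cβ (S), which are erythro, that is anti when ring G–Cα–Cβ–Cγ is drawn as a zigzag. The fragile groups are the p-oxygenated benzylic alcohol at Cα (ionises in acid and can epimerise), the alkyl cinnamate (excludes hydroxide, alkoxide and hydrogenation at the end, and can migrate from the Cγ to the Cα oxygen under base) and four phenols of very different acidity. The real difficulty is the Cβ–O bond: the ring B phenol oxygen is flanked by two methoxy groups, and substitution at a secondary Cβ next to a benzylic carbinol is slow, prone to elimination and would have to be stereospecific. The key step uses the 1,2-relationship of the Cα hydroxyl and the Cβ aryl ether: read backwards, the Cα–Cβ bond is the one formed when the benzylic carbon of a ring G benzyl ether shifts onto the oxygen-bearing terminus of an allyl group, with Cγ hidden in the propenyl group left on Cβ. The ring B oxygen can therefore be attached to an sp carbon by conjugate addition before any stereocentre exists.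

## Logic of the disconnections

25 to 24. Three O–Si bonds are cut (ring G oxygen, Cα oxygen, 7-oxygen). Buffered fluoride is the one deprotection that the ester and the benzylic alcohol both tolerate. The gain is a last step that touches no carbon. The demand is that every protecting group still present at the end is a silyl group.

24 to 22 and 23. The acyl C–O bond at Cγ is cut. The ester is the most base-sensitive group, so it enters after all strongly basic and oxidative steps. The gain is removal of the whole cinnamate. The demand is a single reactive aliphatic hydroxyl in 22, with its acidic 7-phenol masked, and activation of the alcohol rather than of 23, so that the phenol of 23 needs no protection.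

22 to 19. The Cγ–O bond and the C=C bond of the propenyl group are exchanged: Cγ is the alkene carbon attached to Cβ. The gain is that Cγ needs no protecting group through the flavone construction. The demand is an oxidant that spares electron-rich arenes, and immediate reduction of the α-aryloxy aldehyde before Cβ can epimerise.

19 to 18. One O–Si bond at the 7-oxygen is cut. The demand is selectivity for the 7-hydroxyl over the chelated 5-hydroxyl.

18 to 16. The O1–C2 bond and the C2=C3 unsaturation of ring C are removed. The gain is an open enone made from two simple halves. The demand is an oxidative cyclisation that leaves the propenyl group, the silyl ethers and ring A intact.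

16 to 14 and 15. The enone C=C bond is cut. The gain is that ring A arrives unprotected in one piece. The demand is a hydroxide-free condensation, because the aryl silyl ether on ring G would not survive aqueous hydroxide.

14 to 13 to 12. The Cα O–Si bond and the acetal C–O bonds are the only changes. The demand is mild acid for the acetal, and a Cα protecting group that prevents iodoetherification onto the propenyl group later.

12 to 10. The Cα–Cβ bond is cut (key disconnection). Both stereocentres and the hindered ether then trace back to one carbinol centre and one alkene geometry. The demand is clean benzylic metalation, [2,3] over [1,2] shift, and anti over syn selectivity.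

10 to 5 and 9. The benzylic C–O bond is cut. The gain is two fragments of similar size. The demand is alkylation of a secondary allylic alkoxide under non-acidic conditions, since 5 ionises easily.

9 to 8 to 7 to 6. Functional group changes at the benzylic carbon and one O–Si bond. The demand is neutral bromination, because 9 is solvolytically labile.

5 to 4. The carbinol C–H bond is cut. The gain is an achiral enone. The demand is enantioface selection by a catalyst, with a hydride source that does not hydroborate the enol ether.

4 to 2 and 3. The aryl O–C(sp2) bond is cut. The hindered ether is made by addition to a triple bond, not by substitution. The demand is (E) selectivity.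

2 to 1. The acetal C–O bonds are cut. The demand is that the aldehyde stays masked through the organolithium step.

## Other disconnections considered

Alternative 1: The cut is the acyl C–O bond at Cγ, made on the prochiral diol A1. In the forward step a lipase transfers the acyl group of vinyl ester A2 to one of the two enantiotopic hydroxymethyl arms and should give mono-ester A3 with Cβ configured.
- In its favour: the step is catalytic and runs at ambient temperature; it installs the cinnamate with no coupling reagent; Cγ is at the right oxidation level from the start; the bromide on ring B would allow a convergent cross-coupling to a preformed chromone.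
- Against it here: cinnamoyl donors are sluggish with serine hydrolases; the di-ortho-substituted aryloxy group sits on the prochiral carbon, so the enantioselectivity would have to be found by screening. Cα would still have to be made afterwards by oxidising the free arm and adding a ring G nucleophile. That passes through an α-aryloxy-β-acyloxy aldehyde that can epimerise or lose the cinnamate by β-elimination. The ester would then have to survive an organometallic addition and the flavone construction, with acyl migration to the new Cα alkoxide as a further risk.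
- Comparison: on structure, A3 holds Cβ, Cγ and the ester but not Cα, whereas 12 holds both stereocentres. On mechanism, enzyme recognition is less predictable than a sigmatropic relay. On step economy, Alternative 1 is equal or better up to Cβ and would remove the late oxidative cleavage and the Mitsunobu step, but it carries the most fragile group through the harshest steps.

Alternative 2: The cut is the Cα–aryl bond. In the forward step the redox-active ester A4 is reduced at the cathode with NiBr2(dme) and a bipyridine ligand, loses CO2, and the C4 radical of the dioxane is joined to aryl iodide A5 to give the trans dioxane A6.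
- In its favour: the coupling is convergent and needs no organolithium; the Cγ oxygen and the protection of both hydroxyls are in place; the trans ring relationship corresponds to the erythro diad; Cβ could come from the chiral pool.
- Against it here: the C4 radical has the aryloxy group on the neighbouring carbon, and β-scission with loss of a phenoxyl radical would compete with capture by nickel. The trans preference of a nearly planar α-oxy radical is likely to be modest. The electron-rich iodide A5 is a slow partner. Above all, the hindered Cβ–O bond of A4 would still have to be made by substitution at a secondary carbon, which is the problem the chosen plan avoids. Removal of the benzylidene acetal needs acid or hydrogenolysis, both awkward late.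
- Comparison: on structure, A6 equals 12 in stereochemical content and is better in that Cγ is already oxygenated and needs no alkene cleavage. On mechanism it is less secure. On step economy it should be comparable after the key step and longer before it.

Alternative 3: The cut is the Cα–H bond. In the forward step a ketoreductase reduces one enantiomer of the racemising keto ester A7 and should fix Cα and Cβ together in A8.
- In its favour: A7 is assembled by phenoxide displacement at a doubly activated carbon, so the hindered ether is made as easily as in the chosen plan (equal on this point). One aqueous, ambient step would set both centres, and ester reduction would give the Cγ alcohol without osmium or a protecting group change.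
- Against it here: the enzyme must accept a ketone between two bulky aryl-bearing groups and deliver the erythro isomer in the right absolute sense, which can only be found by screening. Racemisation must outpace reduction without retro-Claisen cleavage in buffer. The ring B bromide must later be turned into the flavone in the presence of the benzylic alcohol.
- Comparison: on structure, A8 is closer to the target than 12. On mechanism, the chosen plan rests on substrate control that can be analysed in advance, the alternative on empirical catalyst control. On step economy, Alternative 3 is the better plan by several steps if a suitable enzyme exists.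

Key step: step 8

Remarks on the chemistry:
- Locants: Cα, Cβ and Cγ are the chain carbons; ring G is the 3-methoxy-4-oxyphenyl on Cα; ring B is the 3,5-dimethoxyphenyl whose 4-oxygen is on Cβ.
- Re-derivation of the CIP descriptors shows that the (R,E) ether 10 leads to (1R,2S,3E)-12, which is the (αR,βS) erythro diad of 25. No structure needed correcting.
- The precursor keeps the TIPS ether and the dioxolane, both inert to n-BuLi. Two reagent choices are changed instead: catecholborane replaces borane in the reduction (the enol ether would be hydroborated), and the chalcone is made without hydroxide (assumption: an aryl TIPS ether does not survive aqueous-alcoholic hydroxide).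
- The transient centres of 17 and 20 are formed as mixtures; they are destroyed in the same step.

## Steps

Step 1
Reactants: 1 syringaldehyde
Product: 2 4-(1,3-dioxolan-2-yl)-2,6-dimethoxyphenol
Conditions: ethylene glycol (5 equiv), p-TsOH (2 mol%), toluene, reflux, Dean–Stark; Et3N quench
Reagents that add atoms: ethylene glycol, OCCO
Why: Acid-catalysed acetalisation driven by azeotropic removal of water; the acid is neutralised before concentration because the para-hydroxy acetal is acid-labile.

Step 2
Reactants: 2 4-(1,3-dioxolan-2-yl)-2,6-dimethoxyphenol; 3 but-3-yn-2-one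
Product: 4 (E)-4-[4-(1,3-dioxolan-2-yl)-2,6-dimethoxyphenoxy]but-3-en-2-one
Conditions: DABCO (10 mol%), CH2Cl2, 0 °C → rt
Reagents that add atoms: none
Why: Amine-catalysed oxa-Michael addition of a phenol to an ynone; DABCO adds first and is displaced by the phenoxide (addition–elimination), which gives the (E)-β-aryloxy enone and forms the crowded aryl–O bond at an sp carbon.

Step 3
Reactants: 4 (E)-4-[4-(1,3-dioxolan-2-yl)-2,6-dimethoxyphenoxy]but-3-en-2-one
Product: 5 (R,E)-4-[4-(1,3-dioxolan-2-yl)-2,6-dimethoxyphenoxy]but-3-en-2-ol
Conditions: (S)-2-methyl-CBS-oxazaborolidine (20 mol%), catecholborane (1.8 equiv), toluene, −78 °C; MeOH, aq. NaHCO3; Et3N-washed silica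
Reagents that add atoms: none
Why: Corey–Bakshi–Shibata reduction in which the alkenyl group is the large substituent, so the (S) catalyst delivers hydride to give the (R) carbinol; catecholborane does not hydroborate the enol ether, and the ionisable allylic alcohol is kept away from acid.

Step 4
Reactants: 6 vanillin
Product: 7 3-methoxy-4-(triisopropylsilyloxy)benzaldehyde
Conditions: TIPSCl (1.1 equiv), imidazole (2.2 equiv), DMF, rt
Reagents that add atoms: triisopropylsilyl chloride, CC(C)[Si](Cl)(C(C)C)C(C)C
Why: Standard silylation of a phenol; the TIPS ether is chosen because it is inert to NaH and to n-BuLi at −78 °C.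

Step 5
Reactants: 7 3-methoxy-4-(triisopropylsilyloxy)benzaldehyde
Product: 8 [3-methoxy-4-(triisopropylsilyloxy)phenyl]methanol
Conditions: NaBH4, THF/EtOH, 0 °C
Reagents that add atoms: none
Why: Borohydride reduction of an aromatic aldehyde; brief exposure at 0 °C leaves the aryl silyl ether intact.

Step 6
Reactants: 8 [3-methoxy-4-(triisopropylsilyloxy)phenyl]methanol
Product: 9 4-(bromomethyl)-2-methoxy-1-(triisopropylsilyloxy)benzene
Conditions: CBr4 (1.2 equiv), PPh3 (1.2 equiv), CH2Cl2, 0 °C; used at once
Reagents that add atoms: carbon tetrabromide, BrC(Br)(Br)Br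
Why: Appel bromination under neutral conditions, which suits an electron-rich benzylic bromide that solvolyses easily.

Step 7
Reactants: 5 (R,E)-4-[4-(1,3-dioxolan-2-yl)-2,6-dimethoxyphenoxy]but-3-en-2-ol; 9 4-(bromomethyl)-2-methoxy-1-(triisopropylsilyloxy)benzene
Product: 10 (R,E)-4-[4-(1,3-dioxolan-2-yl)-2,6-dimethoxyphenoxy]but-3-en-2-yl 3-methoxy-4-(triisopropylsilyloxy)benzyl ether
Conditions: NaH (1.2 equiv), Bu4NI (5 mol%), THF/DMF, 0 °C → rt
Reagents that add atoms: none
Why: Williamson etherification of the alkoxide with a reactive benzylic bromide; the carbinol C–O bond is not touched, so the (R) configuration and the (E) enol ether are kept, and no acid is present.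

Step 8
Reactants: 10 (R,E)-4-[4-(1,3-dioxolan-2-yl)-2,6-dimethoxyphenoxy]but-3-en-2-yl 3-methoxy-4-(triisopropylsilyloxy)benzyl ether
Product: 12 (1R,2S,3E)-2-[4-(1,3-dioxolan-2-yl)-2,6-dimethoxyphenoxy]-1-[3-methoxy-4-(triisopropylsilyloxy)phenyl]pent-3-en-1-ol, via α-lithio benzyl ether 11 (not isolated)
Conditions: n-BuLi (1.3 equiv), THF, −78 °C; aq. NH4Cl
Reagents that add atoms: none
Why: n-BuLi, guided by the ether oxygen, removes a benzylic proton of 10 to give 11, whose carbanion attacks the aryloxy-bearing alkene terminus while the allylic C–O bond breaks in a concerted suprafacial [2,3]-sigmatropic shift through a five-membered envelope transition state. The closest known reaction type is the [2,3]-Wittig rearrangement of benzyl allyl ethers with chirality transfer from a secondary allylic carbinol carbon; no ring is closed. At Cβ the new bond forms on the alkene face from which the C–O bond departs, and the methyl group of the carbinol carbon sits pseudo-equatorial, so the (R) carbinol centre is relayed to (S) at Cβ and the new alkene is (E). At Cα the ring G aryl group prefers the exo position of the envelope, which with an (E) enol ether places hydroxyl and aryloxy anti (erythro) and gives (R). The step needs benzylic deprotonation in preference to ortho-metalation of ring B and to the vinylic C–H, [2,3] over [1,2] shift, and anti over syn; these are served by the oxygen-directed benzylic position, the low temperature, and the (E) geometry fixed in step 2. The dioxolane and the aryl TIPS ether are inert to n-BuLi at −78 °C.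

Step 9
Reactants: 12 (1R,2S,3E)-2-[4-(1,3-dioxolan-2-yl)-2,6-dimethoxyphenoxy]-1-[3-methoxy-4-(triisopropylsilyloxy)phenyl]pent-3-en-1-ol
Product: 13 4-{[(1R,2S,3E)-1-hydroxy-1-[3-methoxy-4-(triisopropylsilyloxy)phenyl]pent-3-en-2-yl]oxy}-3,5-dimethoxybenzaldehyde
Conditions: pyridinium p-toluenesulfonate (10 mol%), acetone/H2O (9:1), 40 °C
Reagents that add atoms: water, O
Why: Mild acid hydrolysis of an aryl dioxolane that is activated by the para oxygen; these conditions are too weak to ionise the benzylic alcohol or to cleave the aryl silyl ether.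

Step 10
Reactants: 13 4-{[(1R,2S,3E)-1-hydroxy-1-[3-methoxy-4-(triisopropylsilyloxy)phenyl]pent-3-en-2-yl]oxy}-3,5-dimethoxybenzaldehyde
Product: 14 4-{[(1R,2S,3E)-1-(tert-butyldimethylsilyloxy)-1-[3-methoxy-4-(triisopropylsilyloxy)phenyl]pent-3-en-2-yl]oxy}-3,5-dimethoxybenzaldehyde
Conditions: TBSOTf (1.3 equiv), 2,6-lutidine (2.5 equiv), CH2Cl2, −78 → 0 °C
Reagents that add atoms: tert-butyldimethylsilyl triflate, CC(C)(C)[Si](C)(C)OS(=O)(=O)C(F)(F)F
Why: Silylation of a hindered secondary alcohol with a silyl triflate; the ether blocks iodoetherification onto the propenyl group in step 12 and acyl migration after step 15.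

Step 11
Reactants: 14 4-{[(1R,2S,3E)-1-(tert-butyldimethylsilyloxy)-1-[3-methoxy-4-(triisopropylsilyloxy)phenyl]pent-3-en-2-yl]oxy}-3,5-dimethoxybenzaldehyde; 15 2',4',6'-trihydroxyacetophenone
Product: 16 (E)-chalcone: (E)-1-(2,4,6-trihydroxyphenyl)-3-(3,5-dimethoxyphenyl)prop-2-en-1-one whose ring B 4-oxygen carries the (1R,2S,3E)-1-(tert-butyldimethylsilyloxy)-1-[3-methoxy-4-(triisopropylsilyloxy)phenyl]pent-3-en-2-yl group
Conditions: 15 (1.3 equiv), LiN(SiMe3)2 (5.5 equiv), THF, −78 → 0 °C; then 14, −78 °C → rt; 1 M HCl to pH 4
Reagents that add atoms: none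
Why: Claisen–Schmidt condensation run through the lithium polyanion of the unprotected hydroxyacetophenone; the aldolate eliminates (E1cB) to the (E) enone, no hydroxide is present to attack the aryl silyl ether, and ring A needs no protecting group.

Step 12
Reactants: 16 (E)-chalcone described in step 11
Product: 18 5,7-dihydroxyflavone: 5,7-dihydroxy-2-(3,5-dimethoxyphenyl)chromen-4-one whose ring B 4-oxygen carries the same (1R,2S,3E) silylated pentenyl group, via flavanone 17 (not isolated)
Conditions: I2 (1.2 equiv), pyridine, 90 °C; aq. Na2S2O3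
Reagents that add atoms: none
Why: Iodine-mediated oxidative cyclisation: the 2'-phenol adds to the enone (oxa-Michael) to give 17, which is iodinated at C3 through its enol and loses HI to pyridine; the basic medium protects the silyl ethers, and the Cα stereocentre is not involved.

Step 13
Reactants: 18 5,7-dihydroxyflavone described in step 12
Product: 19 5-hydroxy-7-(triisopropylsilyloxy)flavone: compound 18 with the 7-hydroxyl as its TIPS ether
Conditions: TIPSCl (1.2 equiv), imidazole (2.5 equiv), DMF, 0 °C → rt
Reagents that add atoms: triisopropylsilyl chloride, CC(C)[Si](Cl)(C(C)C)C(C)C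
Why: Selective silylation of the acidic 7-hydroxyl; the 5-hydroxyl is held in a hydrogen bond to the C4 carbonyl and does not react, and it stays inert in step 15.

Step 14
Reactants: 19 5-hydroxy-7-(triisopropylsilyloxy)flavone described in step 13
Product: 22 (2S,3R)-3-(tert-butyldimethylsilyloxy)-2-{4-[5-hydroxy-4-oxo-7-(triisopropylsilyloxy)-4H-chromen-2-yl]-2,6-dimethoxyphenoxy}-3-[3-methoxy-4-(triisopropylsilyloxy)phenyl]propan-1-ol, via vicinal diol 20 (not isolated), via α-aryloxy aldehyde 21 (not isolated)
Conditions: OsO4 (2 mol%), NaIO4 (4 equiv), 2,6-lutidine (2 equiv), 1,4-dioxane/H2O (3:1), rt; extract; then NaBH4, THF/EtOH, −20 °C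
Reagents that add atoms: osmium tetroxide, O=[Os](=O)(=O)=O; sodium periodate, [Na+].[O-]I(=O)(=O)=O
Why: Lemieux–Johnson cleavage of the only electron-rich alkene (osmium spares the electron-rich arenes that ozone would attack), followed by borohydride reduction. The aldehyde 21 is reduced cold and without purification so that Cβ does not epimerise; the flavone carbonyl is far less reactive than the aldehyde.

Step 15
Reactants: 22 primary alcohol described in step 14; 23 (E)-p-coumaric acid
Product: 24 Cγ p-coumarate: compound 22 with its primary hydroxyl esterified by (E)-3-(4-hydroxyphenyl)prop-2-enoic acid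
Conditions: 23 (1.5 equiv), PPh3 (1.5 equiv), diisopropyl azodicarboxylate (1.5 equiv), THF, 0 °C → rt
Reagents that add atoms: none
Why: Mitsunobu esterification, which activates the alcohol and not the acid; the carboxylic acid is far more acidic than the phenol of 23, so the ester forms chemoselectively without phenol protection, and substitution at the primary Cγ touches no stereocentre.

Step 16
Reactants: 24 Cγ p-coumarate described in step 15
Product: 25 target
Conditions: Bu4NF (6 equiv), AcOH (6 equiv), THF, 0 °C → rt
Reagents that add atoms: none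
Why: Fluoride-mediated cleavage of the two aryl TIPS ethers and the Cα TBS ether; buffering with acetic acid keeps phenoxide and alkoxide concentrations low, so that ester cleavage and γ→α acyl migration are suppressed.

## Compound list

1 | syringaldehyde | COc1cc(C=O)cc(OC)c1O | starting material
2 | 4-(1,3-dioxolan-2-yl)-2,6-dimethoxyphenol | COc1cc(C2OCCO2)cc(OC)c1O | intermediate
3 | but-3-yn-2-one | CC(=O)C#C | starting material
4 | (E)-4-[4-(1,3-dioxolan-2-yl)-2,6-dimethoxyphenoxy]but-3-en-2-one | CC(=O)/C=C/Oc1c(OC)cc(C2OCCO2)cc1OC | intermediate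
5 | (R,E)-4-[4-(1,3-dioxolan-2-yl)-2,6-dimethoxyphenoxy]but-3-en-2-ol | O[C@H](C)/C=C/Oc1c(OC)cc(C2OCCO2)cc1OC | intermediate
6 | vanillin | COc1cc(C=O)ccc1O | starting material
7 | 3-methoxy-4-(triisopropylsilyloxy)benzaldehyde | COc1cc(C=O)ccc1O[Si](C(C)C)(C(C)C)C(C)C | intermediate
8 | [3-methoxy-4-(triisopropylsilyloxy)phenyl]methanol | COc1cc(CO)ccc1O[Si](C(C)C)(C(C)C)C(C)C | intermediate
9 | 4-(bromomethyl)-2-methoxy-1-(triisopropylsilyloxy)benzene | COc1cc(CBr)ccc1O[Si](C(C)C)(C(C)C)C(C)C | intermediate
10 | (R,E)-4-[4-(1,3-dioxolan-2-yl)-2,6-dimethoxyphenoxy]but-3-en-2-yl 3-methoxy-4-(triisopropylsilyloxy)benzyl ether | COc1cc(CO[C@H](C)/C=C/Oc2c(OC)cc(C3OCCO3)cc2OC)ccc1O[Si](C(C)C)(C(C)C)C(C)C | intermediate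
11 | benzylic α-lithio derivative of 10 | COc1cc(C([Li])O[C@H](C)/C=C/Oc2c(OC)cc(C3OCCO3)cc2OC)ccc1O[Si](C(C)C)(C(C)C)C(C)C | intermediate
12 | (1R,2S,3E)-2-[4-(1,3-dioxolan-2-yl)-2,6-dimethoxyphenoxy]-1-[3-methoxy-4-(triisopropylsilyloxy)phenyl]pent-3-en-1-ol | COc1cc([C@@H](O)[C@H](/C=C/C)Oc2c(OC)cc(C3OCCO3)cc2OC)ccc1O[Si](C(C)C)(C(C)C)C(C)C | intermediate
13 | 4-{[(1R,2S,3E)-1-hydroxy-1-[3-methoxy-4-(triisopropylsilyloxy)phenyl]pent-3-en-2-yl]oxy}-3,5-dimethoxybenzaldehyde | COc1cc([C@@H](O)[C@H](/C=C/C)Oc2c(OC)cc(C=O)cc2OC)ccc1O[Si](C(C)C)(C(C)C)C(C)C | intermediate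
14 | 4-{[(1R,2S,3E)-1-(tert-butyldimethylsilyloxy)-1-[3-methoxy-4-(triisopropylsilyloxy)phenyl]pent-3-en-2-yl]oxy}-3,5-dimethoxybenzaldehyde | COc1cc([C@@H](O[Si](C)(C)C(C)(C)C)[C@H](/C=C/C)Oc2c(OC)cc(C=O)cc2OC)ccc1O[Si](C(C)C)(C(C)C)C(C)C | intermediate
15 | 2',4',6'-trihydroxyacetophenone | CC(=O)c1c(O)cc(O)cc1O | starting material
16 | (E)-2',4',6'-trihydroxychalcone carrying the silylated (1R,2S,3E)-pentenyl ether on the ring B 4-oxygen | COc1cc([C@@H](O[Si](C)(C)C(C)(C)C)[C@H](/C=C/C)Oc2c(OC)cc(/C=C/C(=O)c3c(O)cc(O)cc3O)cc2OC)ccc1O[Si](C(C)C)(C(C)C)C(C)C | intermediate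
17 | 5,7-dihydroxyflavanone corresponding to 16 (both C2 epimers) | COc1cc([C@@H](O[Si](C)(C)C(C)(C)C)[C@H](/C=C/C)Oc2c(OC)cc(C3CC(=O)c4c(O)cc(O)cc4O3)cc2OC)ccc1O[Si](C(C)C)(C(C)C)C(C)C | intermediate
18 | 5,7-dihydroxyflavone with Cα O-TBS, ring G O-TIPS and the (E)-propenyl group on Cβ | COc1cc([C@@H](O[Si](C)(C)C(C)(C)C)[C@H](/C=C/C)Oc2c(OC)cc(-c3cc(=O)c4c(O)cc(O)cc4o3)cc2OC)ccc1O[Si](C(C)C)(C(C)C)C(C)C | intermediate
19 | 7-O-TIPS ether of 18 | COc1cc([C@@H](O[Si](C)(C)C(C)(C)C)[C@H](/C=C/C)Oc2c(OC)cc(-c3cc(=O)c4c(O)cc(O[Si](C(C)C)(C(C)C)C(C)C)cc4o3)cc2OC)ccc1O[Si](C(C)C)(C(C)C)C(C)C | intermediate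
20 | vicinal diol from dihydroxylation of the propenyl group of 19 (diol centres as a mixture) | COc1cc([C@@H](O[Si](C)(C)C(C)(C)C)[C@H](C(O)C(C)O)Oc2c(OC)cc(-c3cc(=O)c4c(O)cc(O[Si](C(C)C)(C(C)C)C(C)C)cc4o3)cc2OC)ccc1O[Si](C(C)C)(C(C)C)C(C)C | intermediate
21 | α-aryloxy aldehyde at Cγ (geometry at Cα and Cβ unchanged) | COc1cc([C@@H](O[Si](C)(C)C(C)(C)C)[C@H](C=O)Oc2c(OC)cc(-c3cc(=O)c4c(O)cc(O[Si](C(C)C)(C(C)C)C(C)C)cc4o3)cc2OC)ccc1O[Si](C(C)C)(C(C)C)C(C)C | intermediate
22 | (2S,3R)-3-(tert-butyldimethylsilyloxy)-2-{4-[5-hydroxy-4-oxo-7-(triisopropylsilyloxy)-4H-chromen-2-yl]-2,6-dimethoxyphenoxy}-3-[3-methoxy-4-(triisopropylsilyloxy)phenyl]propan-1-ol | COc1cc([C@@H](O[Si](C)(C)C(C)(C)C)[C@H](CO)Oc2c(OC)cc(-c3cc(=O)c4c(O)cc(O[Si](C(C)C)(C(C)C)C(C)C)cc4o3)cc2OC)ccc1O[Si](C(C)C)(C(C)C)C(C)C | intermediate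
23 | (E)-p-coumaric acid | OC(=O)/C=C/c1ccc(O)cc1 | starting material
24 | Cγ (E)-p-coumarate of 22 | COc1cc([C@@H](O[Si](C)(C)C(C)(C)C)[C@H](COC(=O)/C=C/c2ccc(O)cc2)Oc2c(OC)cc(-c3cc(=O)c4c(O)cc(O[Si](C(C)C)(C(C)C)C(C)C)cc4o3)cc2OC)ccc1O[Si](C(C)C)(C(C)C)C(C)C | intermediate
25 | target | COc1cc([C@@H](O)[C@H](COC(=O)/C=C/c2ccc(O)cc2)Oc2c(OC)cc(-c3cc(=O)c4c(O)cc(O)cc4o3)cc2OC)ccc1O | target

## Step count and least certain steps

Total: 16 steps. Longest linear sequence: 13 steps (steps 1–3 and 7–16 from syringaldehyde; the vanillin branch, steps 4–8 onward, is equally long).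

Key step (step 8). The most likely failure is incomplete exo preference of the aryl group, which would erode the anti:syn ratio at Cα; (E)-allyl ethers are known to be the less selective series. Competing ortho-metalation of ring B between the methoxy and acetal groups could also lower conversion. Fallback: setting out from 12 as its mixture of Cα epimers, the alcohol is oxidised with Dess–Martin periodinane (NaHCO3 buffer) to the α-aryloxy ketone F1. F1 is reduced cold with Zn(BH4)2 in Et2O under chelation control (cyclic Cram model, which delivers the anti diad) and comes back to the route at 12. Cβ, which the rearrangement sets by chirality transfer, is kept.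

Enantioselective reduction (step 3). The β-aryloxy enone is a vinylogous ester, so poor facial selectivity or slow reduction is possible, and the product may ionise during isolation. Fallback: setting out from 4, Luche reduction (NaBH4, CeCl3·7H2O, MeOH, −40 °C) gives the racemic alcohol F2. Kinetic resolution with Candida antarctica lipase B and vinyl acetate acylates the (R) enantiomer to the acetate F3 and leaves the (S) alcohol F4, which can be re-oxidised to 4. Methanolysis of F3 (K2CO3, MeOH) comes back to the route at 5.

Polyanion condensation (step 11). Poor solubility or low nucleophilicity of the tetra-lithiated acetophenone may stall the aldol addition, and the aldolate may fail to eliminate. Fallback: setting out from 15 and 14, 15 is converted to 2',4',6'-tris(tert-butyldimethylsilyloxy)acetophenone F5 (TBSCl, imidazole, DMF). Its lithium enolate (LiN(iPr)2, THF, −78 °C) is added to 14 to give the β-hydroxy ketone F6. K2CO3 in MeOH then dehydrates F6 and removes the three carbonyl-activated aryl TBS ethers, which comes back to the route at 16.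

Oxidative cyclisation (step 12). Iodination of the electron-rich ring A, addition of iodine and pyridine across the propenyl group, or partial loss of silyl groups at 90 °C may lower the yield. Fallback (non-oxidative, by way of a 1,3-diketone): setting out from 14, Pinnick oxidation (NaClO2, NaH2PO4, 2-methylbut-2-ene) gives the acid F7. 1-Chloro-N,N,2-trimethylpropenylamine converts F7 to the acid chloride F8. C-acylation of the lithium polyanion of 15 (LiN(SiMe3)2, THF, −78 °C) gives the β-diketone F9. Cyclodehydration (camphorsulfonic acid cat., toluene, 60 °C) comes back to the route at 18, bypassing 16.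

Global desilylation (step 16). The hindered Cα silyl ether may be slow to leave; forcing the conditions would invite γ→α acyl migration or loss of the ester. Fallback: setting out from 22, the Cα TBS ether is removed first with HF·pyridine in THF/pyridine to give the diol F10. Mitsunobu esterification with 23, selective for the primary hydroxyl, gives the ester F11 with the Cα hydroxyl free. A short treatment with Bu4NF/AcOH then removes only the two aryl TIPS ethers and comes back to the route at 25.

## Further compounds

F1 | step 8 | (S,E)-2-[4-(1,3-dioxolan-2-yl)-2,6-dimethoxyphenoxy]-1-[3-methoxy-4-(triisopropylsilyloxy)phenyl]pent-3-en-1-one | COc1cc(C(=O)[C@H](/C=C/C)Oc2c(OC)cc(C3OCCO3)cc2OC)ccc1O[Si](C(C)C)(C(C)C)C(C)C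
F2 | step 3 | racemic (E)-4-[4-(1,3-dioxolan-2-yl)-2,6-dimethoxyphenoxy]but-3-en-2-ol | CC(O)/C=C/Oc1c(OC)cc(C2OCCO2)cc1OC
F3 | step 3 | (R,E)-4-[4-(1,3-dioxolan-2-yl)-2,6-dimethoxyphenoxy]but-3-en-2-yl acetate | CC(=O)O[C@H](C)/C=C/Oc1c(OC)cc(C2OCCO2)cc1OC
F4 | step 3 | (S,E)-4-[4-(1,3-dioxolan-2-yl)-2,6-dimethoxyphenoxy]but-3-en-2-ol | O[C@@H](C)/C=C/Oc1c(OC)cc(C2OCCO2)cc1OC
F5 | step 11 | 2',4',6'-tris(tert-butyldimethylsilyloxy)acetophenone | CC(=O)c1c(O[Si](C)(C)C(C)(C)C)cc(O[Si](C)(C)C(C)(C)C)cc1O[Si](C)(C)C(C)(C)C
F6 | step 11 | β-hydroxy ketone from the enolate of F5 and aldehyde 14 (carbinol centre as a mixture) | COc1cc([C@@H](O[Si](C)(C)C(C)(C)C)[C@H](/C=C/C)Oc2c(OC)cc(C(O)CC(=O)c3c(O[Si](C)(C)C(C)(C)C)cc(O[Si](C)(C)C(C)(C)C)cc3O[Si](C)(C)C(C)(C)C)cc2OC)ccc1O[Si](C(C)C)(C(C)C)C(C)C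
F7 | step 12 | 4-{[(1R,2S,3E)-1-(tert-butyldimethylsilyloxy)-1-[3-methoxy-4-(triisopropylsilyloxy)phenyl]pent-3-en-2-yl]oxy}-3,5-dimethoxybenzoic acid | COc1cc([C@@H](O[Si](C)(C)C(C)(C)C)[C@H](/C=C/C)Oc2c(OC)cc(C(=O)O)cc2OC)ccc1O[Si](C(C)C)(C(C)C)C(C)C
F8 | step 12 | acid chloride of F7 | COc1cc([C@@H](O[Si](C)(C)C(C)(C)C)[C@H](/C=C/C)Oc2c(OC)cc(C(=O)Cl)cc2OC)ccc1O[Si](C(C)C)(C(C)C)C(C)C
F9 | step 12 | 1-(2,4,6-trihydroxyphenyl)-3-aryl-propane-1,3-dione from F8 and 15 | COc1cc([C@@H](O[Si](C)(C)C(C)(C)C)[C@H](/C=C/C)Oc2c(OC)cc(C(=O)CC(=O)c3c(O)cc(O)cc3O)cc2OC)ccc1O[Si](C(C)C)(C(C)C)C(C)C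
F10 | step 16 | (1R,2S)-diol: compound 22 without the Cα silyl group | COc1cc([C@@H](O)[C@H](CO)Oc2c(OC)cc(-c3cc(=O)c4c(O)cc(O[Si](C(C)C)(C(C)C)C(C)C)cc4o3)cc2OC)ccc1O[Si](C(C)C)(C(C)C)C(C)C
F11 | step 16 | Cγ (E)-p-coumarate of F10 with the Cα hydroxyl free | COc1cc([C@@H](O)[C@H](COC(=O)/C=C/c2ccc(O)cc2)Oc2c(OC)cc(-c3cc(=O)c4c(O)cc(O[Si](C(C)C)(C(C)C)C(C)C)cc4o3)cc2OC)ccc1O[Si](C(C)C)(C(C)C)C(C)C
A1 | alternative 1 | 2-(4-bromo-2,6-dimethoxyphenoxy)propane-1,3-diol | OCC(CO)Oc1c(OC)cc(Br)cc1OC
A2 | alternative 1 | vinyl (E)-3-[4-(tert-butyldimethylsilyloxy)phenyl]prop-2-enoate | C=COC(=O)/C=C/c1ccc(O[Si](C)(C)C(C)(C)C)cc1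
A3 | alternative 1 | mono-p-coumarate of A1 with Cβ configured | OC[C@H](COC(=O)/C=C/c1ccc(O[Si](C)(C)C(C)(C)C)cc1)Oc1c(OC)cc(Br)cc1OC
A4 | alternative 2 | N-hydroxyphthalimide ester of 5-[2,6-dimethoxy-4-(methoxycarbonyl)phenoxy]-2-phenyl-1,3-dioxane-4-carboxylic acid | O=C(ON1C(=O)c2ccccc2C1=O)C1OC(c2ccccc2)OC[C@@H]1Oc1c(OC)cc(C(=O)OC)cc1OC
A5 | alternative 2 | 4-iodo-2-methoxy-1-(triisopropylsilyloxy)benzene | COc1cc(I)ccc1O[Si](C(C)C)(C(C)C)C(C)C
A6 | alternative 2 | trans-4-aryl-5-aryloxy-2-phenyl-1,3-dioxane | COc1cc([C@H]2OC(c3ccccc3)OC[C@@H]2Oc2c(OC)cc(C(=O)OC)cc2OC)ccc1O[Si](C(C)C)(C(C)C)C(C)C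
A7 | alternative 3 | racemic ethyl 2-(4-bromo-2,6-dimethoxyphenoxy)-3-[3-methoxy-4-(triisopropylsilyloxy)phenyl]-3-oxopropanoate | COc1cc(C(=O)C(C(=O)OCC)Oc2c(OC)cc(Br)cc2OC)ccc1O[Si](C(C)C)(C(C)C)C(C)C
A8 | alternative 3 | erythro α-aryloxy-β-hydroxy ester | COc1cc([C@@H](O)[C@H](C(=O)OCC)Oc2c(OC)cc(Br)cc2OC)ccc1O[Si](C(C)C)(C(C)C)C(C)C
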